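**Plan**

1. Retrosynthesis: both interflavan bonds are cut (top C4–middle C6 last, middle C4–bottom C6 before it). Ring C of the middle unit is then opened at C3–C4 and at the O1–C2 enol ether bond. This leaves a phloroglucinaldehyde, an α-benzyloxy aryl ketone and (−)-epicatechin, which is used twice.
2. Forward: epicatechin gives the bromine-capped bottom nucleophile 3 and top electrophile 5. Aldehyde 7 is O-vinylated to the aryl enediol diether 14. Ring C of the middle unit then closes by C3–C4 bond formation with hydride capture at C2, followed by a bromine cap, the lower 4→6 coupling, the upper 4→6 coupling and global hydrogenolysis.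
3. Enabling feature: in 14 the formyl carbon (future C4) sits ortho to O1 on the 2,4,6-trioxygenated ring A. C3 of the vinyl group is β to both O1 and the catechol ring B, so C3 is the nucleophilic terminus and C2 carries the cation. The aldehyde oxygen stays on C4 as the leaving group of a flavan-3,4-diol (leucoanthocyanidin-type) extension unit.
4. Stereochemistry: top and bottom stereocentres come from epicatechin. Middle C3 comes from the chiral counteranion of the key step, and middle C2 from hydride delivery anti to the pseudoaxial 3-benzyloxy group (2,3-cis). Both interflavan C4 centres come from arene attack trans to the 3-oxygen (4β). The 4→6 regiochemistry comes from bromine caps.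

Key step: step 9

Remark: the sense of induction of the chiral acid in step 9 cannot be predicted with certainty; the enantiomer of the catalyst that gives the (2R,3S,4R) series is used, the choice to be confirmed by correlating 18 with material from the step 9 fallback, and the C4 configuration of 16 and 17 does not reach the target because that centre is ionized in step 11.

**Route**

Step 1
Reactants: 1 (−)-epicatechin
Product: 2 5,7,3',4'-tetra-O-benzyl-(−)-epicatechin
Conditions: BnBr (4.4 equiv), K2CO3, DMF, 0 °C to rt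
Reagents that add atoms: benzyl bromide, BrCc1ccccc1
Why: Williamson etherification in which the carbonate base alkylates the four phenols and leaves the secondary 3-OH free; no stereocentre is touched.

Step 2
Reactants: 2 5,7,3',4'-tetra-O-benzyl-(−)-epicatechin
Product: 3 8-bromo-5,7,3',4'-tetra-O-benzyl-(−)-epicatechin
Conditions: NBS (1.0 equiv), CH2Cl2, −78 °C to rt
Reagents that add atoms: N-bromosuccinimide, O=C1CCC(=O)N1Br
Why: Electrophilic aromatic bromination at C8, the most nucleophilic position of ring A in benzylated flavan-3-ols, which leaves C6 as the only nucleophilic site of the bottom unit.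

Step 3
Reactants: 2 5,7,3',4'-tetra-O-benzyl-(−)-epicatechin
Product: 4 6,8-dibromo-5,7,3',4'-tetra-O-benzyl-(−)-epicatechin
Conditions: NBS (2.1 equiv), CH2Cl2, 0 °C to rt
Reagents that add atoms: N-bromosuccinimide, O=C1CCC(=O)N1Br
Why: Electrophilic aromatic bromination with two equivalents caps C6 and C8, so the top unit can later act only as an electrophile.

Step 4
Reactants: 4 6,8-dibromo-5,7,3',4'-tetra-O-benzyl-(−)-epicatechin
Product: 5 6,8-dibromo-4β-(2-ethoxyethoxy)-5,7,3',4'-tetra-O-benzyl-(−)-epicatechin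
Conditions: DDQ (2 equiv), 2-ethoxyethanol (5 equiv), CH2Cl2, rt; then DMAP
Reagents that add atoms: 2-ethoxyethanol, CCOCCO
Why: DDQ benzylic oxidation (hydride abstraction at C4 assisted by ring A) with capture of the cation by the alcohol trans to the 3-OH, so the new C4 centre should be 4β under substrate control.

Step 5
Reactants: 6 2,4,6-trihydroxybenzaldehyde
Product: 7 2,4-bis(benzyloxy)-6-hydroxybenzaldehyde
Conditions: BnBr (2.1 equiv), K2CO3 (2.1 equiv), DMF, rt
Reagents that add atoms: benzyl bromide, BrCc1ccccc1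
Why: Williamson etherification that stops at the dibenzyl ether because the last ortho hydroxyl is hydrogen-bonded to the formyl group and is the least nucleophilic.

Step 6
Reactants: 8 4-bromo-1,2-bis(benzyloxy)benzene; 9 2-(benzyloxy)-N-methoxy-N-methylacetamide
Product: 11 2-(benzyloxy)-1-[3,4-bis(benzyloxy)phenyl]ethan-1-one, via arylmagnesium bromide 10 (not isolated)
Conditions: Mg, THF, reflux; then 9, THF, 0 °C; aq. NH4Cl
Reagents that add atoms: none
Why: Weinreb ketone synthesis, in which the chelated tetrahedral adduct prevents a second addition of the Grignard reagent.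

Step 7
Reactants: 11 2-(benzyloxy)-1-[3,4-bis(benzyloxy)phenyl]ethan-1-one
Product: 13 (Z)-2-(benzyloxy)-1-[3,4-bis(benzyloxy)phenyl]ethenyl trifluoromethanesulfonate, via potassium enolate 12 (not isolated)
Conditions: KN(SiMe3)2, THF, −78 °C; then PhNTf2, −78 °C to 0 °C
Reagents that add atoms: N-phenylbis(trifluoromethanesulfonimide), O=S(=O)(N(c1ccccc1)S(=O)(=O)C(F)(F)F)C(F)(F)F
Why: Enolate O-sulfonylation; aryl ketone enolates form with the oxygen cis to the α-substituent (helped here by potassium chelation to the benzyloxy oxygen), which should give the Z triflate.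

Step 8
Reactants: 7 2,4-bis(benzyloxy)-6-hydroxybenzaldehyde; 13 (Z)-2-(benzyloxy)-1-[3,4-bis(benzyloxy)phenyl]ethenyl trifluoromethanesulfonate
Product: 14 2,4-bis(benzyloxy)-6-{[(Z)-2-(benzyloxy)-1-[3,4-bis(benzyloxy)phenyl]ethenyl]oxy}benzaldehyde
Conditions: Pd2(dba)3 (2.5 mol%), tBuXPhos (6 mol%), K3PO4, toluene, 80 °C
Reagents that add atoms: none
Why: Palladium-catalysed C–O cross-coupling of an enol triflate with a phenol (Buchwald–Hartwig-type etherification) with retention of alkene geometry; the weak phosphate base spares the aldehyde, and the other alkene geometry would lead to the same target, since it changes only the C4 centre that is ionized in step 11.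

Step 9
Reactants: 14 2,4-bis(benzyloxy)-6-{[(Z)-2-(benzyloxy)-1-[3,4-bis(benzyloxy)phenyl]ethenyl]oxy}benzaldehyde
Product: 16 (2R,3S,4R)-3,5,7-tris(benzyloxy)-2-[3,4-bis(benzyloxy)phenyl]-4-(triethylsilyloxy)chromane, via oxocarbenium ion 15 (not isolated)
Conditions: Et3SiH (1.5 equiv), imidodiphosphorimidate Brønsted acid (BINOL-derived IDPi, 3 mol%; enantiomer chosen for the drawn configuration of 16), CH2Cl2, −78 to −40 °C; Et3N quench
Reagents that add atoms: triethylsilane, CC[SiH](CC)CC
Why: Proposed new method: the acid is silylated by Et3SiH and passes Et3Si+ to the aldehyde oxygen; the aryl-stabilized silyloxocarbenium ion at C4 is attacked by C3 of the enediol diether, the positive charge lands on C2 as the 2-aryl oxocarbenium ion 15, and 15 takes hydride from Et3SiH, which regenerates the silylium catalyst. The closest known reaction types are silylium-counteranion-catalysed Mukaiyama aldol and Prins reactions of aromatic aldehydes and the Et3SiH reduction of 1-aryl oxocarbenium ions used for C-aryl glycosides. Ring C closes in a 6-endo-trig mode with respect to the enol ether (exo with respect to the carbonyl group). C3 is controlled by the chiral counteranion, which pairs with the cationic C4 terminus during C–C bond formation and differentiates the enantiotopic faces of the achiral substrate. C2 is controlled by the substrate: the 3-benzyloxy group is pseudoaxial in 15 to avoid A(1,2) strain with the coplanar 2-aryl group, so hydride enters antiperiplanar to it and gives the 2,3-cis ether; C4 forms with the silyloxy group pseudoequatorial and is given up in step 11. The step needs attack through C3 and not C2 (secured by the two cation-stabilizing donors on C2 and by six- over five-membered ring formation) and hydride capture by 15 in preference to the much less electrophilic trialkoxyaryl silyloxocarbenium ion.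

Step 10
Reactants: 16 (2R,3S,4R)-3,5,7-tris(benzyloxy)-2-[3,4-bis(benzyloxy)phenyl]-4-(triethylsilyloxy)chromane
Product: 17 (2R,3S,4R)-8-bromo-3,5,7-tris(benzyloxy)-2-[3,4-bis(benzyloxy)phenyl]-4-(triethylsilyloxy)chromane
Conditions: NBS (1.0 equiv), CH2Cl2, −78 °C
Reagents that add atoms: N-bromosuccinimide, O=C1CCC(=O)N1Br
Why: Electrophilic aromatic bromination at C8, which caps the most nucleophilic position of the extension unit against self-condensation and forces the later top unit onto C6.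

Step 11
Reactants: 17 (2R,3S,4R)-8-bromo-3,5,7-tris(benzyloxy)-2-[3,4-bis(benzyloxy)phenyl]-4-(triethylsilyloxy)chromane; 3 8-bromo-5,7,3',4'-tetra-O-benzyl-(−)-epicatechin
Product: 18 3-O-benzyl-8-bromo-5,7,3',4'-tetra-O-benzylepicatechin-(4β→6)-8-bromo-5,7,3',4'-tetra-O-benzylepicatechin
Conditions: 3 (3 equiv), TMSOTf (0.5 equiv), CH2Cl2, −78 °C; Et3N quench
Reagents that add atoms: none
Why: Lewis-acid-promoted SN1 interflavan coupling (Friedel–Crafts alkylation by the C4 benzylic cation); 3 can react only at C6 and attacks trans to the 3-benzyloxy and 2-aryl groups, which should set C4 as 4β whatever the configuration of the silyl ether, and the excess of 3 suppresses self-condensation through C6 of 17.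

Step 12
Reactants: 18 3-O-benzyl-8-bromo-5,7,3',4'-tetra-O-benzylepicatechin-(4β→6)-8-bromo-5,7,3',4'-tetra-O-benzylepicatechin; 5 6,8-dibromo-4β-(2-ethoxyethoxy)-5,7,3',4'-tetra-O-benzyl-(−)-epicatechin
Product: 19 6,8-dibromo-5,7,3',4'-tetra-O-benzylepicatechin-(4β→6)-3-O-benzyl-8-bromo-5,7,3',4'-tetra-O-benzylepicatechin-(4β→6)-8-bromo-5,7,3',4'-tetra-O-benzylepicatechin
Conditions: 5 (1.3 equiv), TMSOTf (0.5 equiv), CH2Cl2, −78 to −40 °C; Et3N quench
Reagents that add atoms: none
Why: Lewis-acid-promoted SN1 interflavan coupling; the only free ring A position of 18 is C6 of the middle unit and the fully capped cation from 5 cannot self-condense, so the arene should add trans to the 3-OH of the top unit (4β).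

Step 13
Reactants: 19 6,8-dibromo-5,7,3',4'-tetra-O-benzylepicatechin-(4β→6)-3-O-benzyl-8-bromo-5,7,3',4'-tetra-O-benzylepicatechin-(4β→6)-8-bromo-5,7,3',4'-tetra-O-benzylepicatechin
Product: 20 epicatechin-(4β→6)-epicatechin-(4β→6)-epicatechin (CNP0163146.2)
Conditions: H2 (1 atm), Pd(OH)2/C, Et3N (6 equiv), THF/MeOH/H2O, rt
Reagents that add atoms: none
Why: Hydrogenolysis of the thirteen benzyl ethers and hydrodebromination of the four aryl bromides in one operation; Et3N buffers the HBr so the acid-labile interflavan bonds survive, and no stereocentre is affected.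

**Compound list**

1 | (−)-epicatechin | O[C@@H]1Cc2c(O)cc(O)cc2O[C@@H]1c1ccc(O)c(O)c1 | starting material
2 | 5,7,3',4'-tetra-O-benzyl-(−)-epicatechin | O[C@@H]1Cc2c(OCc9ccccc9)cc(OCc9ccccc9)cc2O[C@@H]1c8ccc(OCc9ccccc9)c(OCc9ccccc9)c8 | intermediate
3 | 8-bromo-5,7,3',4'-tetra-O-benzyl-(−)-epicatechin | O[C@@H]1Cc2c(OCc9ccccc9)cc(OCc9ccccc9)c(Br)c2O[C@@H]1c8ccc(OCc9ccccc9)c(OCc9ccccc9)c8 | intermediate
4 | 6,8-dibromo-5,7,3',4'-tetra-O-benzyl-(−)-epicatechin | O[C@@H]1Cc2c(OCc9ccccc9)c(Br)c(OCc9ccccc9)c(Br)c2O[C@@H]1c8ccc(OCc9ccccc9)c(OCc9ccccc9)c8 | intermediate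
5 | 6,8-dibromo-4β-(2-ethoxyethoxy)-5,7,3',4'-tetra-O-benzyl-(−)-epicatechin (2,3-cis, 3,4-trans) | O[C@@H]1[C@@H](OCCOCC)c2c(OCc9ccccc9)c(Br)c(OCc9ccccc9)c(Br)c2O[C@@H]1c8ccc(OCc9ccccc9)c(OCc9ccccc9)c8 | intermediate
6 | 2,4,6-trihydroxybenzaldehyde | O=Cc1c(O)cc(O)cc1O | starting material
7 | 2,4-bis(benzyloxy)-6-hydroxybenzaldehyde | O=Cc1c(O)cc(OCc9ccccc9)cc1OCc9ccccc9 | intermediate
8 | 4-bromo-1,2-bis(benzyloxy)benzene | Brc1ccc(OCc2ccccc2)c(OCc2ccccc2)c1 | starting material
9 | 2-(benzyloxy)-N-methoxy-N-methylacetamide | CON(C)C(=O)COCc1ccccc1 | starting material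
10 | [3,4-bis(benzyloxy)phenyl]magnesium bromide | Br[Mg]c8ccc(OCc9ccccc9)c(OCc9ccccc9)c8 | intermediate
11 | 2-(benzyloxy)-1-[3,4-bis(benzyloxy)phenyl]ethan-1-one | O=C(COCc9ccccc9)c8ccc(OCc9ccccc9)c(OCc9ccccc9)c8 | intermediate
12 | potassium (Z)-enolate of 11 | [K+].[O-]/C(c8ccc(OCc9ccccc9)c(OCc9ccccc9)c8)=C\OCc9ccccc9 | intermediate
13 | (Z)-2-(benzyloxy)-1-[3,4-bis(benzyloxy)phenyl]ethenyl trifluoromethanesulfonate | FC(F)(F)S(=O)(=O)O/C(c8ccc(OCc9ccccc9)c(OCc9ccccc9)c8)=C\OCc9ccccc9 | intermediate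
14 | 2,4-bis(benzyloxy)-6-{[(Z)-2-(benzyloxy)-1-[3,4-bis(benzyloxy)phenyl]ethenyl]oxy}benzaldehyde | O=Cc1c(OCc9ccccc9)cc(OCc9ccccc9)cc1O/C(c8ccc(OCc9ccccc9)c(OCc9ccccc9)c8)=C\OCc9ccccc9 | intermediate
15 | ring C oxocarbenium ion (O1=C2 cation) with cis 3-benzyloxy and 4-triethylsilyloxy groups, paired with the catalyst anion | c1c(OCc9ccccc9)cc2c(c1OCc9ccccc9)[C@@H](O[Si](CC)(CC)CC)[C@@H](OCc9ccccc9)C(c8ccc(OCc9ccccc9)c(OCc9ccccc9)c8)=[O+]2 | intermediate
16 | (2R,3S,4R)-3,5,7-tris(benzyloxy)-2-[3,4-bis(benzyloxy)phenyl]-4-(triethylsilyloxy)chromane (2-aryl, 3-benzyloxy and 4-silyloxy all cis) | c1c(OCc9ccccc9)cc2c(c1OCc9ccccc9)[C@@H](O[Si](CC)(CC)CC)[C@@H](OCc9ccccc9)[C@@H](c8ccc(OCc9ccccc9)c(OCc9ccccc9)c8)O2 | intermediate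
17 | (2R,3S,4R)-8-bromo-3,5,7-tris(benzyloxy)-2-[3,4-bis(benzyloxy)phenyl]-4-(triethylsilyloxy)chromane | c1c(OCc9ccccc9)c(Br)c2c(c1OCc9ccccc9)[C@@H](O[Si](CC)(CC)CC)[C@@H](OCc9ccccc9)[C@@H](c8ccc(OCc9ccccc9)c(OCc9ccccc9)c8)O2 | intermediate
18 | 3-O-benzyl-8-bromo-5,7,3',4'-tetra-O-benzylepicatechin-(4β→6)-8-bromo-5,7,3',4'-tetra-O-benzylepicatechin | c1c(OCc9ccccc9)c(Br)c2c(c1OCc9ccccc9)[C@H](c1c(OCc9ccccc9)c(Br)c3c(c1OCc9ccccc9)C[C@@H](O)[C@@H](c8ccc(OCc9ccccc9)c(OCc9ccccc9)c8)O3)[C@@H](OCc9ccccc9)[C@@H](c8ccc(OCc9ccccc9)c(OCc9ccccc9)c8)O2 | intermediate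
19 | 6,8-dibromo-5,7,3',4'-tetra-O-benzylepicatechin-(4β→6)-3-O-benzyl-8-bromo-5,7,3',4'-tetra-O-benzylepicatechin-(4β→6)-8-bromo-5,7,3',4'-tetra-O-benzylepicatechin | c9ccccc9COc1c(Br)c(OCc9ccccc9)c2c(c1Br)O[C@H](c8ccc(OCc9ccccc9)c(OCc9ccccc9)c8)[C@H](O)[C@H]2c1c(OCc9ccccc9)c(Br)c2c(c1OCc9ccccc9)[C@H](c1c(OCc9ccccc9)c(Br)c3c(c1OCc9ccccc9)C[C@@H](O)[C@@H](c8ccc(OCc9ccccc9)c(OCc9ccccc9)c8)O3)[C@@H](OCc9ccccc9)[C@@H](c8ccc(OCc9ccccc9)c(OCc9ccccc9)c8)O2 | intermediate
20 | epicatechin-(4β→6)-epicatechin-(4β→6)-epicatechin (CNP0163146.2) | Oc1cc(O)c2c(c1)O[C@H](c1ccc(O)c(O)c1)[C@H](O)[C@H]2c1c(O)cc2c(c1O)[C@H](c1c(O)cc3c(c1O)C[C@@H](O)[C@@H](c1ccc(O)c(O)c1)O3)[C@@H](O)[C@@H](c1ccc(O)c(O)c1)O2 | target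

**Totals**

Total step count: 13. Longest linear sequence: 8 steps (steps 6, 7, 8, 9, 10, 11, 12, 13).

**Steps most likely to fail**

Step 9 (Proposed new method). The counteranion may discriminate the two faces of C3 poorly. Cation 15 may also be diverted: attack through C2 (five-membered ring), loss of the C3 proton followed by ionization at C4 to a flavylium ion, or a second hydride transfer at C4. The fallback uses known chemistry and takes ring C of the middle unit from the chiral pool. It sets out from 3. O-Benzylation (NaH, BnBr, DMF) should give 8-bromo-3,5,7,3',4'-penta-O-benzyl-(−)-epicatechin F1. DDQ oxidation in the presence of 2-ethoxyethanol (CH2Cl2, rt) should give 8-bromo-4β-(2-ethoxyethoxy)-3,5,7,3',4'-penta-O-benzyl-(−)-epicatechin F2. TMSOTf-promoted coupling of F2 with an excess of 3 at −78 °C returns to the route at 18. The same material would serve to assign the catalyst antipode.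

Step 8. Reductive elimination from palladium may be slow for the hindered, chelating salicylaldehyde phenoxide, and the phenoxide may instead take the sulfonyl group from the triflate. The fallback reverses the polarity of the vinyl partner and sets out from 13. Miyaura borylation (bis(pinacolato)diboron, PdCl2(dppf), KOAc, dioxane) should give (E)-2-{2-(benzyloxy)-1-[3,4-bis(benzyloxy)phenyl]ethenyl}-4,4,5,5-tetramethyl-1,3,2-dioxaborolane F3. Chan–Lam–Evans oxidative coupling of F3 with 7 (Cu(OAc)2, pyridine, air, molecular sieves, CH2Cl2, rt) comes back at 14.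

Step 12. C6 of the middle unit in 18 is shielded by two benzyloxy groups and by the bottom unit, so the cation from 5 may decompose before it is captured. The fallback forms this hindered bond on a monomer by orthogonal activation and sets out from 17. Exchange of the silyl ether (2,6-dimethylbenzenethiol, BF3·OEt2, CH2Cl2, −78 °C) should give (2R,3S,4S)-8-bromo-3,5,7-tris(benzyloxy)-2-[3,4-bis(benzyloxy)phenyl]-4-(2,6-dimethylphenylthio)chromane F4, with the 4β-thioether trans to the 3-benzyloxy group. The thioether is inert to oxophilic acid, so BF3·OEt2-promoted coupling of 5 with C6 of F4 should give 6,8-dibromo-5,7,3',4'-tetra-O-benzylepicatechin-(4β→6)-3-O-benzyl-8-bromo-4β-(2,6-dimethylphenylthio)-5,7,3',4'-tetra-O-benzylepicatechin F5. Thiophilic activation of F5 with AgBF4 in the presence of 3 (THF, 0 °C) comes back at 19.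

**Further compounds**

F1 | step 9 | 8-bromo-3,5,7,3',4'-penta-O-benzyl-(−)-epicatechin | c9ccccc9CO[C@@H]1Cc2c(OCc9ccccc9)cc(OCc9ccccc9)c(Br)c2O[C@@H]1c8ccc(OCc9ccccc9)c(OCc9ccccc9)c8
F2 | step 9 | 8-bromo-4β-(2-ethoxyethoxy)-3,5,7,3',4'-penta-O-benzyl-(−)-epicatechin | c9ccccc9CO[C@@H]1[C@@H](OCCOCC)c2c(OCc9ccccc9)cc(OCc9ccccc9)c(Br)c2O[C@@H]1c8ccc(OCc9ccccc9)c(OCc9ccccc9)c8
F3 | step 8 | (E)-2-{2-(benzyloxy)-1-[3,4-bis(benzyloxy)phenyl]ethenyl}-4,4,5,5-tetramethyl-1,3,2-dioxaborolane | CC1(C)OB(OC1(C)C)/C(c8ccc(OCc9ccccc9)c(OCc9ccccc9)c8)=C\OCc9ccccc9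
F4 | step 12 | (2R,3S,4S)-8-bromo-3,5,7-tris(benzyloxy)-2-[3,4-bis(benzyloxy)phenyl]-4-(2,6-dimethylphenylthio)chromane | c1c(OCc9ccccc9)c(Br)c2c(c1OCc9ccccc9)[C@H](Sc1c(C)cccc1C)[C@@H](OCc9ccccc9)[C@@H](c8ccc(OCc9ccccc9)c(OCc9ccccc9)c8)O2
F5 | step 12 | 6,8-dibromo-5,7,3',4'-tetra-O-benzylepicatechin-(4β→6)-3-O-benzyl-8-bromo-4β-(2,6-dimethylphenylthio)-5,7,3',4'-tetra-O-benzylepicatechin | c9ccccc9COc1c(Br)c(OCc9ccccc9)c2c(c1Br)O[C@H](c8ccc(OCc9ccccc9)c(OCc9ccccc9)c8)[C@H](O)[C@H]2c1c(OCc9ccccc9)c(Br)c2c(c1OCc9ccccc9)[C@H](Sc1c(C)cccc1C)[C@@H](OCc9ccccc9)[C@@H](c8ccc(OCc9ccccc9)c(OCc9ccccc9)c8)O2
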